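Ring B is cut at C9–C10 (labdane numbering). In ring B the quaternary C10 with its C20 methyl, the neighbouring C9 that carries the side chain and the exocyclic C8=C17 methylene next to it are the imprint of an allylsilane that adds through C9 to C10 of a ring A enone. One TiCl4-mediated intramolecular Hosomi–Sakurai reaction of 15 therefore closes ring B, forms C9–C10, sets C9 and C10 and releases the methylene. Precursor 15 is a 3-methylcyclohex-2-enone (C2 ketone) with trans C4 ester and C5 tether; the tether ends in a Z-configured silylmethyl alkene bearing the protected C12 oxygen.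

Key step: step 8

Remarks
- Labdane numbering is used for all ring compounds (ring A: C1–C5 and C10; ring B: C5–C10); β is the face of the C20 methyl group. The target is cis-fused (H-5 and C20 both β).
- By the CIP rules the allylsilane in 6, 8, 13 and 15 is Z, because CH2SiMe3 outranks C7 and lies cis to C11. This isomer, with C7 and C11 trans, is the one a chair-like closure needs to place C11 syn to C20, and steps 2 and 3 are chosen to deliver it.
- The R/S labels of C5 and C10 differ between 20 and 22 only because the new C4 methyl changes CIP priorities; no centre is inverted.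
- Assumption: compounds 1, 5, 9, 10 and 25 are taken as catalogue materials.

Step 1
Reactants: 1 hex-3-yne-1,6-diol
Product: 2 6-[(tert-butyldiphenylsilyl)oxy]hex-3-yn-1-ol
Conditions: TBDPSCl (1 equiv), imidazole, 1 (3 equiv), CH2Cl2/DMF, 0 °C to rt
Reagents that add atoms: tert-butyldiphenylsilyl chloride, CC(C)(C)[Si](Cl)(c1ccccc1)c1ccccc1
Why: Statistical monosilylation of a symmetrical diol (silyl ether formation), in which the excess of water-soluble 1 should suppress the bis-ether and is recovered by extraction.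

Step 2
Reactants: 2 6-[(tert-butyldiphenylsilyl)oxy]hex-3-yn-1-ol
Product: 4 (Z)-6-[(tert-butyldiphenylsilyl)oxy]-3-iodohex-3-en-1-ol, via alkenylstannane 3 (not isolated)
Conditions: Bu3SnH (1.1 equiv, slow addition), [Cp*RuCl]4 (1.25 mol %), CH2Cl2, rt; then I2, 0 °C
Reagents that add atoms: iodine, [I][I]
Why: Hydroxyl-directed ruthenium-catalysed trans-hydrostannation should add H and Sn anti across the alkyne with tin on the carbon nearer the free OH, and iododestannylation with retention then leaves the two carbon chains trans.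

Step 3
Reactants: 4 (Z)-6-[(tert-butyldiphenylsilyl)oxy]-3-iodohex-3-en-1-ol; 5 (trimethylsilyl)methylmagnesium chloride
Product: 6 (Z)-6-[(tert-butyldiphenylsilyl)oxy]-3-[(trimethylsilyl)methyl]hex-3-en-1-ol
Conditions: 5 (3 equiv), Pd(PPh3)4 (5 mol %), THF, 0 to 50 °C
Reagents that add atoms: none
Why: Kumada–Corriu coupling of an alkenyl iodide proceeds with retention of alkene geometry, the first equivalent of 5 being spent on the hydroxyl group and the silylmethyl group having no β-hydrogen to lose.

Step 4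
Reactants: 6 (Z)-6-[(tert-butyldiphenylsilyl)oxy]-3-[(trimethylsilyl)methyl]hex-3-en-1-ol
Product: 8 (Z)-tert-butyl({6-iodo-4-[(trimethylsilyl)methyl]hex-3-en-1-yl}oxy)diphenylsilane, via mesylate 7 (not isolated)
Conditions: MsCl, Et3N, CH2Cl2, 0 °C; then NaI, NaHCO3, acetone, 50 °C
Reagents that add atoms: sodium iodide, [Na+].[I-]
Why: Sulfonylation followed by Finkelstein displacement (SN2 at a primary carbon) avoids free iodine and acid, either of which would attack the allylsilane.

Step 5
Reactants: 9 methyl 3,5-dioxocyclohexane-1-carboxylate; 10 (1R,2S,5R)-menthol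
Product: 11 methyl (1S)-3-{[(1R,2S,5R)-5-methyl-2-(propan-2-yl)cyclohexyl]oxy}-5-oxocyclohex-3-ene-1-carboxylate
Conditions: TsOH·H2O (5 mol %), toluene, reflux, Dean–Stark trap; separation of the two C1 diastereomers by chromatography or crystallisation
Reagents that add atoms: none
Why: Acid-catalysed vinylogous ester formation of the achiral dione with an enantiopure alcohol engages the two enantiotopic carbonyl groups without bias, so 11 should form together with its (1R) diastereomer, which differs only at the ester-bearing carbon and should be separable; the configuration of 11 is to be confirmed crystallographically, and because the (1R) diastereomer is simply the enone-transposed isomer of 11, resubmitting it to the same acidic conditions should re-equilibrate it to the mixture for recycling.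

Step 6
Reactants: 11 methyl (1S)-3-(menthyloxy)-5-oxocyclohex-3-ene-1-carboxylate; 8 (Z)-tert-butyl({6-iodo-4-[(trimethylsilyl)methyl]hex-3-en-1-yl}oxy)diphenylsilane
Product: 13 methyl (1S,6R)-6-{(Z)-6-[(tert-butyldiphenylsilyl)oxy]-3-[(trimethylsilyl)methyl]hex-3-en-1-yl}-3-(menthyloxy)-5-oxocyclohex-3-ene-1-carboxylate, via lithium enolate 12 (not isolated)
Conditions: LiN(iPr)2 (1.05 equiv), THF, −78 °C; then 8, DMPU, −78 to −20 °C
Reagents that add atoms: none
Why: Stork–Danheiser α′-alkylation, in which kinetic deprotonation takes the methylene next to the carbonyl group and not the more hindered ester methine, and the iodide approaches the enolate anti to the neighbouring CO2Me group, which sets C5 trans to C4.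

Step 7
Reactants: 13 methyl (1S,6R)-6-(allylsilane tether)-3-(menthyloxy)-5-oxocyclohex-3-ene-1-carboxylate
Product: 15 methyl (1S,2R)-2-{(Z)-6-[(tert-butyldiphenylsilyl)oxy]-3-[(trimethylsilyl)methyl]hex-3-en-1-yl}-3-methyl-5-oxocyclohex-3-ene-1-carboxylate, via tertiary allylic carbinol 14 (not isolated)
Conditions: MeLi, CeCl3, THF, −78 °C; then 1 M HCl, THF, 0 °C to rt
Reagents that add atoms: methyllithium, [Li]C; water, O
Why: 1,2-Addition of MeCeCl2 to the vinylogous ester carbonyl and acid-induced enol ether hydrolysis (Stork–Danheiser enone transposition) give the 3-methyl enone and release menthol, the organocerium reagent being chosen because at −78 °C it should prefer the ketone-like carbonyl to the methyl ester, and no stereocentre is touched.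

Step 8
Reactants: 15 methyl (1S,2R)-2-{(Z)-6-[(tert-butyldiphenylsilyl)oxy]-3-[(trimethylsilyl)methyl]hex-3-en-1-yl}-3-methyl-5-oxocyclohex-3-ene-1-carboxylate
Product: 17 methyl (1S,4aS,5S,8aR)-5-{2-[(tert-butyldiphenylsilyl)oxy]ethyl}-4a-methyl-6-methylidene-3-oxodecahydronaphthalene-1-carboxylate, via titanium enolate 16 (not isolated)
Conditions: TiCl4 (1.5 equiv), CH2Cl2, −78 °C; then saturated aqueous NaHCO3
Reagents that add atoms: none
Why: TiCl4 binds the C2 carbonyl oxygen, C9 of the allylsilane attacks C10 of the activated enone, and the β-silyl cation at C8 collapses with loss of Me3SiCl to the C8=C17 methylene, leaving a titanium enolate that is protonated at C1 on work-up. This is an intramolecular Hosomi–Sakurai conjugate allylation, the known route from 3-methylcyclohex-2-enones to cis-fused bicycles with an angular methyl group. Ring B closes in a 6-exo-trig mode with respect to the enone (C1 stays outside the new ring, C8 and C9 both lie in it). C10 is controlled by C5: the tether can reach C10 only on its own face, and axial attack with the tether pseudo-equatorial on C5 leads to the cis ring fusion (C20 and H-5 syn). C9 is controlled by the alkene geometry in a chair-like forming ring: in the Z-allylsilane C11 is trans to C7, so it takes the equatorial site and ends up syn to C20, which is axial on the new ring. The step needs 1,4- over 1,2-addition and ring closure faster than protodesilylation; attack at C2 would demand a strained bridged eight-membered ring, which secures the first, and strictly anhydrous TiCl4 at −78 °C should secure the second.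

Step 9
Reactants: 17 methyl (1S,4aS,5S,8aR)-5-{2-[(tert-butyldiphenylsilyl)oxy]ethyl}-4a-methyl-6-methylidene-3-oxodecahydronaphthalene-1-carboxylate
Product: 18 the C2 4-methylbenzenesulfonylhydrazone of 17
Conditions: TsNHNH2, MeOH, 50 °C
Reagents that add atoms: 4-methylbenzenesulfonohydrazide, Cc1ccc(cc1)S(=O)(=O)NN
Why: Hydrazone condensation at the unhindered C2 ketone, the only carbonyl group reactive enough, with ester, alkene and silyl ether as spectators.

Step 10
Reactants: 18 the C2 tosylhydrazone of 17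
Product: 20 methyl (1S,4aS,5S,8aR)-5-{2-[(tert-butyldiphenylsilyl)oxy]ethyl}-4a-methyl-6-methylidenedecahydronaphthalene-1-carboxylate, via N-boryl tosylhydrazide 19 (not isolated)
Conditions: catecholborane (2 equiv), CHCl3, 0 °C to rt; then NaOAc·3H2O, reflux
Reagents that add atoms: none
Why: Kabalka reduction, in which catecholborane adds across C=N and acetate then triggers loss of sulfinate and of N2 from the diazene to leave the C2 methylene, while the ester and the 1,1-disubstituted alkene are inert to catecholborane at these temperatures.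

Step 11
Reactants: 20 methyl (1S,4aS,5S,8aR)-5-{2-[(tert-butyldiphenylsilyl)oxy]ethyl}-4a-methyl-6-methylidenedecahydronaphthalene-1-carboxylate
Product: 22 methyl (1S,4aR,5S,8aS)-5-{2-[(tert-butyldiphenylsilyl)oxy]ethyl}-1,4a-dimethyl-6-methylidenedecahydronaphthalene-1-carboxylate, via lithium ester enolate 21 (not isolated)
Conditions: LiN(iPr)2, THF, −78 to 0 °C; then MeI, DMPU, −78 to 0 °C
Reagents that add atoms: methyl iodide, CI
Why: Ester enolate alkylation, in which allylic 1,3-strain should hold enolate 21 in the chair that keeps H-5 in the enolate plane and makes C6 and C20 axial on ring A, so that C20 screens the β-face and methyl iodide enters from the α-face, anti to C20, to give the 4α-methyl 4β-ester.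

Step 12
Reactants: 22 methyl (1S,4aR,5S,8aS)-5-{2-[(tert-butyldiphenylsilyl)oxy]ethyl}-1,4a-dimethyl-6-methylidenedecahydronaphthalene-1-carboxylate
Product: 23 methyl (1S,4aR,5S,8aS)-5-(2-hydroxyethyl)-1,4a-dimethyl-6-methylidenedecahydronaphthalene-1-carboxylate
Conditions: Bu4NF, THF, rt
Reagents that add atoms: none
Why: Fluoride-induced silyl ether cleavage, which the hindered neopentyl methyl ester should survive.

Step 13
Reactants: 23 methyl (1S,4aR,5S,8aS)-5-(2-hydroxyethyl)-1,4a-dimethyl-6-methylidenedecahydronaphthalene-1-carboxylate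
Product: 24 methyl (1S,4aR,5S,8aS)-5-(2-iodoethyl)-1,4a-dimethyl-6-methylidenedecahydronaphthalene-1-carboxylate
Conditions: PPh3, I2, imidazole, CH2Cl2, 0 °C to rt
Reagents that add atoms: iodine, [I][I]
Why: Appel iodination of an unhindered primary alcohol, with the iodine held as the phosphonium complex and imidazole as buffer so that the exocyclic alkene is not touched.

Step 14
Reactants: 25 but-2-yn-1-ol
Product: 26 tert-butyl(but-2-yn-1-yloxy)dimethylsilane
Conditions: TBSCl, imidazole, CH2Cl2, rt
Reagents that add atoms: tert-butyldimethylsilyl chloride, CC(C)(C)[Si](C)(C)Cl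
Why: Standard silyl ether formation, which masks the hydroxyl group for the organometallic steps.

Step 15
Reactants: 26 tert-butyl(but-2-yn-1-yloxy)dimethylsilane
Product: 28 (E)-tert-butyl[(3-iodobut-2-en-1-yl)oxy]dimethylsilane, via alkenylzirconocene chloride 27 (not isolated)
Conditions: Cp2Zr(H)Cl (1.3 equiv), THF, rt; then I2, 0 °C
Reagents that add atoms: iodine, [I][I]
Why: Hydrozirconation is a syn addition that, after equilibration, places zirconium on the less hindered methyl-bearing alkyne carbon, and iodinolysis with retention gives the E-alkenyl iodide.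

Step 16
Reactants: 24 methyl (1S,4aR,5S,8aS)-5-(2-iodoethyl)-1,4a-dimethyl-6-methylidenedecahydronaphthalene-1-carboxylate; 28 (E)-tert-butyl[(3-iodobut-2-en-1-yl)oxy]dimethylsilane
Product: 30 methyl (1S,4aR,5S,8aS)-5-[(E)-5-{[tert-butyl(dimethyl)silyl]oxy}-3-methylpent-3-en-1-yl]-1,4a-dimethyl-6-methylidenedecahydronaphthalene-1-carboxylate, via alkylzinc iodide 29 (not isolated)
Conditions: Zn dust (activated by BrCH2CH2Br and Me3SiCl), LiCl, THF, 40 °C; then 28, PdCl2(dppf) (5 mol %), THF, rt to 45 °C
Reagents that add atoms: none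
Why: Negishi coupling, in which zinc insertion into the primary iodide tolerates the ester and the palladium-catalysed sp3–sp2 coupling keeps the alkenyl geometry, so that C12 and C15 are trans across C13=C14.

Step 17
Reactants: 30 the C15 tert-butyldimethylsilyl ether
Product: 31 methyl (1S,4aR,5S,8aS)-5-[(E)-5-hydroxy-3-methylpent-3-en-1-yl]-1,4a-dimethyl-6-methylidenedecahydronaphthalene-1-carboxylate
Conditions: Bu4NF, THF, 0 °C to rt
Reagents that add atoms: none
Why: Fluoride-induced silyl ether cleavage frees the allylic alcohol needed to direct the epoxidation.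

Step 18
Reactants: 31 methyl (1S,4aR,5S,8aS)-5-[(E)-5-hydroxy-3-methylpent-3-en-1-yl]-1,4a-dimethyl-6-methylidenedecahydronaphthalene-1-carboxylate
Product: 32 methyl (1S,4aR,5S,8aS)-5-{2-[(2R,3R)-3-(hydroxymethyl)-2-methyloxiran-2-yl]ethyl}-1,4a-dimethyl-6-methylidenedecahydronaphthalene-1-carboxylate (CNP0175926.1)
Conditions: Ti(OiPr)4 (10 mol %), D-(−)-diethyl tartrate (12 mol %), t-BuOOH, 4 Å molecular sieves, CH2Cl2, −20 °C
Reagents that add atoms: tert-butyl hydroperoxide, CC(C)(C)OO
Why: Sharpless asymmetric epoxidation, in which the D-(−)-tartrate complex should deliver oxygen to the face of the E-allylic alcohol that gives the (13R,14R)-epoxide (the mirror image of the sense in which the L-(+)-tartrate gives (2S,3S)-epoxygeraniol), while the C8=C17 alkene, not being an allylic alcohol, is left alone.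

Compound list
1 | hex-3-yne-1,6-diol | OCCC#CCCO | starting material
2 | 6-[(tert-butyldiphenylsilyl)oxy]hex-3-yn-1-ol | OCCC#CCCO[Si](c1ccccc1)(c1ccccc1)C(C)(C)C | intermediate
3 | (Z)-6-[(tert-butyldiphenylsilyl)oxy]-3-(tributylstannyl)hex-3-en-1-ol | OCC/C(=C/CCO[Si](c1ccccc1)(c1ccccc1)C(C)(C)C)[Sn](CCCC)(CCCC)CCCC | intermediate (not isolated)
4 | (Z)-6-[(tert-butyldiphenylsilyl)oxy]-3-iodohex-3-en-1-ol | OCC/C(I)=C/CCO[Si](c1ccccc1)(c1ccccc1)C(C)(C)C | intermediate
5 | (trimethylsilyl)methylmagnesium chloride | C[Si](C)(C)C[Mg]Cl | starting material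
6 | (Z)-6-[(tert-butyldiphenylsilyl)oxy]-3-[(trimethylsilyl)methyl]hex-3-en-1-ol | OCC/C(C[Si](C)(C)C)=C/CCO[Si](c1ccccc1)(c1ccccc1)C(C)(C)C | intermediate
7 | methanesulfonate of 6 | CS(=O)(=O)OCC/C(C[Si](C)(C)C)=C/CCO[Si](c1ccccc1)(c1ccccc1)C(C)(C)C | intermediate (not isolated)
8 | (Z)-tert-butyl({6-iodo-4-[(trimethylsilyl)methyl]hex-3-en-1-yl}oxy)diphenylsilane | ICC/C(C[Si](C)(C)C)=C/CCO[Si](c1ccccc1)(c1ccccc1)C(C)(C)C | intermediate
9 | methyl 3,5-dioxocyclohexane-1-carboxylate | COC(=O)C1CC(=O)CC(=O)C1 | starting material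
10 | (1R,2S,5R)-menthol | C[C@@H]1CC[C@H]([C@@H](C1)O)C(C)C | starting material
11 | methyl (1S)-3-{[(1R,2S,5R)-5-methyl-2-(propan-2-yl)cyclohexyl]oxy}-5-oxocyclohex-3-ene-1-carboxylate | O=C1C=C(O[C@@H]2C[C@H](C)CC[C@H]2C(C)C)C[C@H](C(=O)OC)C1 | intermediate
12 | lithium α′-enolate of 11 | [Li]OC1=C[C@@H](C(=O)OC)CC(O[C@@H]2C[C@H](C)CC[C@H]2C(C)C)=C1 | intermediate (not isolated)
13 | methyl (1S,6R)-6-{(Z)-6-[(tert-butyldiphenylsilyl)oxy]-3-[(trimethylsilyl)methyl]hex-3-en-1-yl}-3-(menthyloxy)-5-oxocyclohex-3-ene-1-carboxylate | O=C1C=C(O[C@@H]2C[C@H](C)CC[C@H]2C(C)C)C[C@H](C(=O)OC)[C@H]1CC/C(C[Si](C)(C)C)=C/CCO[Si](c2ccccc2)(c2ccccc2)C(C)(C)C | intermediate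
14 | tertiary allylic carbinol from methyl addition to C10 of 13 (both C10 epimers) | CC1(O)C=C(O[C@@H]2C[C@H](C)CC[C@H]2C(C)C)C[C@H](C(=O)OC)[C@H]1CC/C(C[Si](C)(C)C)=C/CCO[Si](c2ccccc2)(c2ccccc2)C(C)(C)C | intermediate (not isolated)
15 | methyl (1S,2R)-2-{(Z)-6-[(tert-butyldiphenylsilyl)oxy]-3-[(trimethylsilyl)methyl]hex-3-en-1-yl}-3-methyl-5-oxocyclohex-3-ene-1-carboxylate (key-step precursor; C4 ester and C5 tether trans) | O=C1C=C(C)[C@H](CC/C(C[Si](C)(C)C)=C/CCO[Si](c2ccccc2)(c2ccccc2)C(C)(C)C)[C@@H](C(=O)OC)C1 | intermediate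
16 | trichlorotitanium C1=C2 enolate of 17 | C=C1CC[C@H]2[C@](C)(C=C(O[Ti](Cl)(Cl)Cl)C[C@@H]2C(=O)OC)[C@H]1CCO[Si](c3ccccc3)(c3ccccc3)C(C)(C)C | intermediate (not isolated)
17 | methyl (1S,4aS,5S,8aR)-5-{2-[(tert-butyldiphenylsilyl)oxy]ethyl}-4a-methyl-6-methylidene-3-oxodecahydronaphthalene-1-carboxylate (key-step product; cis-fused, H-5, C20, C11 and CO2Me all β) | C=C1CC[C@H]2[C@](C)(CC(=O)C[C@@H]2C(=O)OC)[C@H]1CCO[Si](c3ccccc3)(c3ccccc3)C(C)(C)C | intermediate
18 | C2 tosylhydrazone of 17 (C=N geometry not defined) | C=C1CC[C@H]2[C@](C)(CC(=NNS(=O)(=O)c3ccc(C)cc3)C[C@@H]2C(=O)OC)[C@H]1CCO[Si](c3ccccc3)(c3ccccc3)C(C)(C)C | intermediate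
19 | N-(1,3,2-benzodioxaborol-2-yl) tosylhydrazide from 18 (C2 not defined) | C=C1CC[C@H]2[C@](C)(CC(N(NS(=O)(=O)c3ccc(C)cc3)B3Oc4ccccc4O3)C[C@@H]2C(=O)OC)[C@H]1CCO[Si](c3ccccc3)(c3ccccc3)C(C)(C)C | intermediate (not isolated)
20 | methyl (1S,4aS,5S,8aR)-5-{2-[(tert-butyldiphenylsilyl)oxy]ethyl}-4a-methyl-6-methylidenedecahydronaphthalene-1-carboxylate | C=C1CC[C@H]2[C@](C)(CCC[C@@H]2C(=O)OC)[C@H]1CCO[Si](c3ccccc3)(c3ccccc3)C(C)(C)C | intermediate
21 | lithium C4 ester enolate of 20 | C=C1CC[C@H]2[C@](C)(CCCC2=C(OC)O[Li])[C@H]1CCO[Si](c3ccccc3)(c3ccccc3)C(C)(C)C | intermediate (not isolated)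
22 | methyl (1S,4aR,5S,8aS)-5-{2-[(tert-butyldiphenylsilyl)oxy]ethyl}-1,4a-dimethyl-6-methylidenedecahydronaphthalene-1-carboxylate (4α-methyl, 4β-ester) | C=C1CC[C@H]2[C@](C)(CCC[C@]2(C)C(=O)OC)[C@H]1CCO[Si](c3ccccc3)(c3ccccc3)C(C)(C)C | intermediate
23 | methyl (1S,4aR,5S,8aS)-5-(2-hydroxyethyl)-1,4a-dimethyl-6-methylidenedecahydronaphthalene-1-carboxylate | C=C1CC[C@H]2[C@](C)(CCC[C@]2(C)C(=O)OC)[C@H]1CCO | intermediate
24 | methyl (1S,4aR,5S,8aS)-5-(2-iodoethyl)-1,4a-dimethyl-6-methylidenedecahydronaphthalene-1-carboxylate | C=C1CC[C@H]2[C@](C)(CCC[C@]2(C)C(=O)OC)[C@H]1CCI | intermediate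
25 | but-2-yn-1-ol | CC#CCO | starting material
26 | tert-butyl(but-2-yn-1-yloxy)dimethylsilane | CC#CCO[Si](C)(C)C(C)(C)C | intermediate
27 | (E)-alkenylzirconocene chloride from 26 (Zr on C3) | C/C(=C\CO[Si](C)(C)C(C)(C)C)[Zr](Cl)(C1C=CC=C1)C1C=CC=C1 | intermediate (not isolated)
28 | (E)-tert-butyl[(3-iodobut-2-en-1-yl)oxy]dimethylsilane | C/C(I)=C\CO[Si](C)(C)C(C)(C)C | intermediate
29 | alkylzinc iodide from 24 | C=C1CC[C@H]2[C@](C)(CCC[C@]2(C)C(=O)OC)[C@H]1CC[Zn]I | intermediate (not isolated)
30 | methyl (1S,4aR,5S,8aS)-5-[(E)-5-{[tert-butyl(dimethyl)silyl]oxy}-3-methylpent-3-en-1-yl]-1,4a-dimethyl-6-methylidenedecahydronaphthalene-1-carboxylate | C=C1CC[C@H]2[C@](C)(CCC[C@]2(C)C(=O)OC)[C@H]1CC/C(C)=C/CO[Si](C)(C)C(C)(C)C | intermediate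
31 | methyl (1S,4aR,5S,8aS)-5-[(E)-5-hydroxy-3-methylpent-3-en-1-yl]-1,4a-dimethyl-6-methylidenedecahydronaphthalene-1-carboxylate | C=C1CC[C@H]2[C@](C)(CCC[C@]2(C)C(=O)OC)[C@H]1CC/C(C)=C/CO | intermediate
32 | methyl (1S,4aR,5S,8aS)-5-{2-[(2R,3R)-3-(hydroxymethyl)-2-methyloxiran-2-yl]ethyl}-1,4a-dimethyl-6-methylidenedecahydronaphthalene-1-carboxylate | C=C1CC[C@H]2[C@](C)(CCC[C@]2(C)C(=O)OC)[C@H]1CC[C@@]1(C)O[C@@H]1CO | target

Total step count: 18 (tether branch 4, ring line 12, side-chain iodide branch 2).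
Longest linear sequence: 15 steps (steps 1–4, 6–13, 16–18).

Steps most likely to fail

Step 11 (C4 methylation). Methyl iodide may enter from the wrong face: if the enolate reacts through the flipped chair with C6 equatorial on ring A, C20 no longer screens the β-face and the electrophile enters anti to C6, giving the C4 epimer. The fallback accepts that facial bias but exchanges the oxidation levels of the two C4 substituents, so that the group entering β ends as the ester; it sets out from 20 and returns at 22. Enolate 21 would be alkylated with 4-methoxybenzyl chloromethyl ether to give the 4β-[(4-methoxybenzyloxy)methyl] 4α-ester F1, and LiAlH4 would reduce the 4α-ester to the 4α-hydroxymethyl compound F2. MsCl and Et3N would then give the neopentyl mesylate F3, which LiEt3BH in warm THF should reduce to the 4α-methyl compound F4. DDQ in wet CH2Cl2 would free the 4β-hydroxymethyl compound F5, CrO3/H2SO4 in acetone would oxidise it to the 4β-carboxylic acid F6, and Me3SiCHN2 in MeOH/toluene would convert that acid into 22.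

Step 8 (key step). The hindered trisubstituted allylsilane may be lost by protodesilylation before it adds to the weakly electrophilic β,β-disubstituted enone–TiCl4 complex. The fallback replaces conjugate addition with an allylsilane-terminated cation cyclisation; it sets out from 13 and returns at 17. MeCeCl2 would be added to 13 as in step 7, but the mixture would be quenched with aqueous NaHCO3 so that carbinol 14 is isolated. Catalytic Me3SiOTf in CH2Cl2 at −78 °C should ionise 14 to the alkoxy-substituted allyl cation, a much stronger electrophile at C10, which C9 should capture through the same chair to give the bicyclic C1=C2 menthyl enol ether F7; dilute HCl in THF would then hydrolyse F7 to 17.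

Step 7 (methyl addition). The methyl nucleophile may attack the methyl ester in competition with the vinylogous ester carbonyl. The fallback masks the carboxyl group as its carboxylate, which is inert to MeLi at −78 °C; it sets out from 13 and returns at 15. LiOH in THF/H2O would saponify 13 to the carboxylic acid F8, excess MeLi with CeCl3 at −78 °C followed by 1 M HCl would give the transposed enone acid F9, and Me3SiCHN2 would re-form the methyl ester 15.

Further compounds
F1 | step 11 | methyl 4β-[(4-methoxybenzyloxy)methyl] 4α-carboxylate analogue of 22 (labdane numbering) | C=C1CC[C@H]2[C@](C)(CCC[C@]2(C(=O)OC)COCc3ccc(OC)cc3)[C@H]1CCO[Si](c3ccccc3)(c3ccccc3)C(C)(C)C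
F2 | step 11 | 4α-hydroxymethyl 4β-[(4-methoxybenzyloxy)methyl] compound | C=C1CC[C@H]2[C@](C)(CCC[C@]2(CO)COCc3ccc(OC)cc3)[C@H]1CCO[Si](c3ccccc3)(c3ccccc3)C(C)(C)C
F3 | step 11 | 4α-(methanesulfonyloxymethyl) compound | C=C1CC[C@H]2[C@](C)(CCC[C@]2(COS(C)(=O)=O)COCc3ccc(OC)cc3)[C@H]1CCO[Si](c3ccccc3)(c3ccccc3)C(C)(C)C
F4 | step 11 | 4α-methyl 4β-[(4-methoxybenzyloxy)methyl] compound | C=C1CC[C@H]2[C@](C)(CCC[C@]2(C)COCc3ccc(OC)cc3)[C@H]1CCO[Si](c3ccccc3)(c3ccccc3)C(C)(C)C
F5 | step 11 | 4α-methyl 4β-hydroxymethyl compound | C=C1CC[C@H]2[C@](C)(CCC[C@]2(C)CO)[C@H]1CCO[Si](c3ccccc3)(c3ccccc3)C(C)(C)C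
F6 | step 11 | 4α-methyl 4β-carboxylic acid (free acid of 22) | C=C1CC[C@H]2[C@](C)(CCC[C@]2(C)C(=O)O)[C@H]1CCO[Si](c3ccccc3)(c3ccccc3)C(C)(C)C
F7 | step 8 | C1=C2 menthyl enol ether of 17 | C=C1CC[C@H]2[C@](C)(C=C(O[C@@H]3C[C@H](C)CC[C@H]3C(C)C)C[C@@H]2C(=O)OC)[C@H]1CCO[Si](c3ccccc3)(c3ccccc3)C(C)(C)C
F8 | step 7 | (1S,6R) carboxylic acid of 13 | O=C1C=C(O[C@@H]2C[C@H](C)CC[C@H]2C(C)C)C[C@H](C(=O)O)[C@H]1CC/C(C[Si](C)(C)C)=C/CCO[Si](c2ccccc2)(c2ccccc2)C(C)(C)C
F9 | step 7 | (1S,2R) carboxylic acid of 15 | O=C1C=C(C)[C@H](CC/C(C[Si](C)(C)C)=C/CCO[Si](c2ccccc2)(c2ccccc2)C(C)(C)C)[C@@H](C(=O)O)C1
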